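**Retrosynthetic overview**
1. Last step: the carbon of a lupulone-type enolate opens a C7–C8 epoxide (6-exo-tet). This forms the Cα–C8 bond and closes the spiro-cyclohexane. Cleaving a temporary pyran releases that enolate and the C3 hydroxyl together.
2. Before that: dearomative gem-diprenylation of the one free aromatic carbon (lupulone-type alkylation).
3. Key step: one epoxide-triggered cation–olefin–phenol cyclisation of an oxidised geranyl chain. It makes the cyclopentane (C2–C6 bond) and the temporary pyran (O–C3 bond).
4. Union: Tsuji–Trost coupling of phlorisovalerophenone with an epoxy tosylate. The tosylate comes from geranyl acetate by allylic oxidation and Sharpless epoxidation, the only source of chirality.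
5. Ring order: bought arene → cyclopentane plus temporary pyran → pyran opened → spiro-cyclohexane.

Assumption: enol/keto tautomers are drawn in one arbitrary form (the target as in the given SMILES); terpene carbons keep geraniol numbering (C1 on the ring, C8 the oxidised (E)-methyl, C9 the methyl on C7, C10 the methyl on C3), and Cα is the ring carbon bound to C1.

Step 1
Reactants: 1 phloroglucinol; 2 isovaleryl chloride
Product: 3 phlorisovalerophenone [3-methyl-1-(2,4,6-trihydroxyphenyl)butan-1-one]
Conditions: AlCl3, CH2Cl2–PhNO2, 0 to 40 °C; aq HCl work-up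
Reagents that add atoms: none
Why: Friedel–Crafts acylation of the very electron-rich arene stops after one acyl group because the chelated aryl ketone deactivates the ring, and no stereocentre is formed.

Step 2
Reactants: 4 geranyl acetate
Product: 5 (2E,6E)-8-hydroxygeranyl acetate
Conditions: SeO2 (10 mol %), salicylic acid (10 mol %), t-BuOOH, CH2Cl2, 23 °C
Reagents that add atoms: tert-butyl hydroperoxide CC(C)(C)OO
Why: SeO2-catalysed allylic oxidation (ene reaction, then [2,3]-sigmatropic shift) picks the more electron-rich terminal alkene, the other being deactivated by its allylic acetate, and by its mechanism oxidises only the (E)-methyl group, so C8 is functionalised without creating a stereocentre.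

Step 3
Reactants: 5 (2E,6E)-8-hydroxygeranyl acetate
Product: 7 (6R,7R)-6,7-epoxy-8-tosyloxygeranyl acetate, via epoxy alcohol 6 (not isolated)
Conditions: Ti(OiPr)4 (8 mol %), D-(−)-diethyl tartrate (10 mol %), t-BuOOH, 4 Å MS, CH2Cl2, −20 °C; P(OMe)3; then Et3N, DMAP (cat.), TsCl, −10 °C
Reagents that add atoms: tert-butyl hydroperoxide CC(C)(C)OO; 4-toluenesulfonyl chloride Cc1ccc(cc1)S(=O)(=O)Cl
Why: Sharpless asymmetric epoxidation touches only the alkene of the free allylic alcohol, and the D-(−)-tartrate complex gives the (6R,7R)-epoxide (mirror image of the (2S,3S) products that L-(+)-tartrate gives from (E)-allylic alcohols, typically over 94% ee), which sets C7 for good and C6 for a later inversion, while in situ tosylation is the standard derivatisation of the crude epoxy alcohol.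

Step 4
Reactants: 3 phlorisovalerophenone (2.5 equiv); 7 (6R,7R)-6,7-epoxy-8-tosyloxygeranyl acetate
Product: 8 3-[(2E,6R,7R)-6,7-epoxy-8-tosyloxygeranyl]phlorisovalerophenone
Conditions: Pd(PPh3)4 (5 mol %), THF, 40 °C (the acetate set free is the base)
Reagents that add atoms: none
Why: Tsuji–Trost allylic alkylation, in which zerovalent palladium ionises only the allylic acetate, the soft ring carbon attacks the unhindered terminus C1 (O-allyl ethers re-ionise and funnel to carbon), the (E)-geometry is kept because syn–anti exchange would need a σ-complex at tertiary C3, excess arene suppresses double allylation, and the stereocentres are untouched.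

Step 5
Reactants: 8 3-[(2E,6R,7R)-6,7-epoxy-8-tosyloxygeranyl]phlorisovalerophenone
Product: 9 cis-fused cyclopenta[b]chroman hydroxy tosylate (2S,3R,6R,7S) [6-isovaleryl-5,7-dihydroxychroman; ether oxygen para to the acyl group and bound to C3; cyclopentane C2-C3-C4-C5-C6; C6 carries C(OH)(CH3)CH2OTs trans to C1]
Conditions: Ph4PBF4 (20 mol %), (CF3)2CHOH, 0 °C; then TsOH·H2O (5 mol %), 23 °C
Reagents that add atoms: none
Why: Proposed new method: the hydrogen-bond-donor medium activates the epoxide, whose C7–O bond is held back by the electron-withdrawing CH2OTs group, so the C2=C3 alkene attacks secondary C6 from the back (5-exo, inversion at C6, C7 untouched), the (E)-alkene places C1 and the C7 substituent trans on the new ring (sets C2), and every kinetic quench of the C3 cation (bridged ether to the C7 oxygen, trans-fused ether, alkenes) is reversible under the acid finish and drains into the unstrained cis-fused aryl ether with the bulky C7 group on its convex face, which puts oxygen on C3 cis to C1; the closest known reaction types are epoxide-initiated cation–olefin cyclisations terminated by phenols and the distal opening of 2,3-epoxy alcohol derivatives.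

Step 6
Reactants: 9 cis-fused cyclopenta[b]chroman hydroxy tosylate; 10 prenyl bromide (2.3 equiv)
Product: 13 8,8-diprenyl dearomatised pyran epoxide (2S,3R,6R,7S) [vinylogous ester; gem-diprenyl carbon next to the enol-ether carbon; C6 carries the 2-methyloxiran-2-yl group], via epoxide chroman 11 (not isolated), via monoprenyl chroman 12 (not isolated)
Conditions: KOH (4 equiv), H2O–THF 1:1, 0 to 23 °C
Reagents that add atoms: none
Why: Intramolecular Williamson closure (the C7 oxygen attacks C8, so C7 is retained) is followed by the base-mediated dearomative C-alkylation known from the classical lupulone synthesis, in which water solvates the phenoxide oxygens so that carbon reacts, the first prenyl enters the only free ring carbon, the second enters the same carbon because Cα is shielded by the folded cis-fused tricycle, and the new quaternary carbon bears two identical groups and is not stereogenic.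

Step 7
Reactants: 13 8,8-diprenyl dearomatised pyran epoxide
Product: 15 target CNP0198642.3 (spiro S; 2S,3R,6R,7R), via ring-opened enolate 14 (not isolated)
Conditions: KOH (8 equiv), DMSO–H2O 9:1, 45 °C; then aq NaH2PO4 to pH 5
Reagents that add atoms: water O
Why: Proposed new method: hydroxide adds to the enol-ether carbon of the vinylogous ester and expels the tertiary alkoxide by C(sp2)–O cleavage (C3 keeps its configuration), the released lupulone-type enolate cannot O-alkylate through a small ring, so Cα opens the epoxide at CH2 (6-exo-tet, C7 untouched, chair transition state that can only give the trans-hydrindane with equatorial C7–O), using the face that leaves the carbonyl next to the bulky diprenyl carbon equatorial and the flat acyl-enolate edge axial, which is the required spiro configuration; the closest known reaction types are the LiOH cleavage of hindered vinylogous esters at the end of polyprenylated acylphloroglucinol syntheses and enolate epoxide-opening spirocyclisations.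

**Compound list**
1 | phloroglucinol | Oc1cc(O)cc(O)c1 | starting material
2 | isovaleryl chloride | CC(C)CC(=O)Cl | starting material
3 | phlorisovalerophenone | CC(C)CC(=O)c1c(O)cc(O)cc1O | intermediate
4 | geranyl acetate | CC(C)=CCC/C(C)=C/COC(C)=O | starting material
5 | (2E,6E)-8-hydroxygeranyl acetate | CC(=O)OC/C=C(C)/CC/C=C(C)/CO | intermediate
6 | (6R,7R)-6,7-epoxy-8-hydroxygeranyl acetate | CC(=O)OC/C=C(C)/CC[C@H]1O[C@]1(C)CO | intermediate
7 | (6R,7R)-6,7-epoxy-8-tosyloxygeranyl acetate | CC(=O)OC/C=C(C)/CC[C@H]1O[C@]1(C)COS(=O)(=O)c2ccc(C)cc2 | intermediate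
8 | 3-[(2E,6R,7R)-6,7-epoxy-8-tosyloxygeranyl]phlorisovalerophenone | CC(C)CC(=O)c1c(O)cc(O)c(C/C=C(C)/CC[C@H]2O[C@]2(C)COS(=O)(=O)c3ccc(C)cc3)c1O | intermediate
9 | cis-fused cyclopenta[b]chroman hydroxy tosylate (2S,3R,6R,7S) | CC(C)CC(=O)c1c(O)cc2O[C@]3(C)CC[C@@H]([C@](C)(O)COS(=O)(=O)c4ccc(C)cc4)[C@@H]3Cc2c1O | intermediate
10 | prenyl bromide (1-bromo-3-methylbut-2-ene) | CC(C)=CCBr | starting material
11 | epoxide chroman (2S,3R,6R,7S) | CC(C)CC(=O)c1c(O)cc2O[C@]3(C)CC[C@@H]([C@@]4(C)CO4)[C@@H]3Cc2c1O | intermediate
12 | monoprenyl chroman epoxide | CC(C)CC(=O)c1c(O)c(CC=C(C)C)c2O[C@]3(C)CC[C@@H]([C@@]4(C)CO4)[C@@H]3Cc2c1O | intermediate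
13 | 8,8-diprenyl dearomatised pyran epoxide | CC(C)CC(=O)C1=C(O)C2=C(O[C@]3(C)CC[C@@H]([C@@]4(C)CO4)[C@@H]3C2)C(CC=C(C)C)(CC=C(C)C)C1=O | intermediate
14 | ring-opened lupulone-type hydroxy epoxide (drawn neutral; present as its enolate) | CC(C)CC(=O)C1=C(O)C(C[C@H]2[C@@H](CC[C@@]2(C)O)[C@@]3(C)CO3)=C(O)C(CC=C(C)C)(CC=C(C)C)C1=O | intermediate
15 | CNP0198642.3 | CC(C)=CCC1(CC=C(C)C)C(=O)[C@@]2(C[C@H]3[C@@H](CC[C@@]3(C)O)[C@](C)(O)C2)C(=O)C(C(=O)CC(C)C)=C1O | target

**Totals:** 7 steps. The longest linear sequence is 6 steps (4 → 5 → 7 → 8 → 9 → 13 → 15).

**Three steps most likely to fail**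

Step 5. The risk is 6-endo opening at C7, or rearrangement of the epoxide, instead of 5-exo attack at C6. The fallback replaces inductive control by chelation control. It sets out from 6, which is isolated without tosylation and joined to 3 under the conditions of step 4 to give the epoxy alcohol arene F1. TiCl2(OiPr)2 in CH2Cl2 at −78 °C ties the epoxide oxygen and the C8 alkoxide into a five-membered chelate. By the rule for 2,3-epoxy alcohols this chelate is opened at the distal carbon C6, and the acid finish of step 5 then gives the chroman diol F2. Bu2SnO-catalysed tosylation (TsCl, Et3N) picks the primary hydroxyl of the 1,2-diol and comes back to the route at 9.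

Step 6. The risk is O-alkylation, or a second prenylation at Cα instead of the prenyl-bearing carbon. The fallback prenylates before any ring is made. It sets out from 3, which is alkylated with 10 (2 equiv, KOH, H2O, 0 °C); the geminal isomer is separated from the 3,5-isomer to give the diprenyl trione F3. Allylation with 7 under zerovalent palladium, as in step 4, can now only hit the one free carbon and gives the acyclic lupulone analogue F4. MeAlCl2 with 2,6-di-tert-butylpyridine in CH2Cl2 at −78 to −20 °C leaves no free acid, so the prenyl groups survive. The good enolate leaving group lets the Lewis acid alone equilibrate the C3–O bond, which gives the pyran hydroxy tosylate F5. K2CO3 in MeOH closes the epoxide and comes back to the route at 13.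

Step 7. The risk is that hydroxide opens the epoxide before the hindered, anionic vinylogous ester is cleaved, or that spiro selectivity is low. The fallback separates unmasking from ring closure. It sets out from 13, which is deliberately taken through both hydrolyses (KOH, aqueous DMSO, 90 °C) to the ring-opened 7,8-diol F6. Mitsunobu cyclodehydration (PPh3, DIAD, THF) activates only the primary C8 hydroxyl, and the neighbouring C7 hydroxyl re-forms epoxide 14. The acidic trione, deprotonated by the hydrazide base, then closes the ring and comes back to the route at 15. Spiro epimers, if formed, are separated at this point.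

**Further compounds**
F1 | step 5 | epoxy alcohol arene, 3-[(2E,6R,7R)-6,7-epoxy-8-hydroxygeranyl]phlorisovalerophenone | CC(C)CC(=O)c1c(O)cc(O)c(C/C=C(C)/CC[C@H]2O[C@]2(C)CO)c1O
F2 | step 5 | chroman diol (2S,3R,6R,7S) | CC(C)CC(=O)c1c(O)cc2O[C@]3(C)CC[C@@H]([C@](C)(O)CO)[C@@H]3Cc2c1O
F3 | step 6 | diprenyl trione, 2-isovaleryl-4,4-diprenylcyclohexane-1,3,5-trione (enol form) | CC(C)CC(=O)C1=C(O)C=C(O)C(CC=C(C)C)(CC=C(C)C)C1=O
F4 | step 6 | acyclic lupulone analogue with the (6R,7R)-epoxy tosylate chain on Cα | CC(C)CC(=O)C1=C(O)C(C/C=C(C)/CC[C@H]2O[C@]2(C)COS(=O)(=O)c3ccc(C)cc3)=C(O)C(CC=C(C)C)(CC=C(C)C)C1=O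
F5 | step 6 | pyran hydroxy tosylate (2S,3R,6R,7S) | CC(C)CC(=O)C1=C(O)C2=C(O[C@]3(C)CC[C@@H]([C@](C)(O)COS(=O)(=O)c4ccc(C)cc4)[C@@H]3C2)C(CC=C(C)C)(CC=C(C)C)C1=O
F6 | step 7 | ring-opened 7,8-diol (2S,3R,6R,7S) | CC(C)CC(=O)C1=C(O)C(C[C@H]2[C@@H](CC[C@@]2(C)O)[C@](C)(O)CO)=C(O)C(CC=C(C)C)(CC=C(C)C)C1=O
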